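The plan rests on excising C8 and its methyl from the seven-membered ring (C1, C10, C9, C8, C7, C6, C5). What remains is a trans-fused hydrindan-7-one, a rigid five/six ring system on which the C1/C5 fusion, the C4 carbinol and the oxygenated C6 can be controlled more reliably than on a flexible cycloheptane. A single scandium-catalysed insertion of diazoethane into the C7–C9 bond then creates C7–C8 and C8–C9, converts the cyclohexanone into the cycloheptanone and places the methyl-bearing carbon next to the C7 carbonyl, from where the C8=C9 alkene is reached by dehydrogenation. The precursor is the 1β-methyl trans-hydrindan-7-one with a 4β-trimethylsilyloxy-4α-isopropyl carbinol and an equatorial 6α-silyloxy group.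

Key step: step 9

Remarks
- Positions are labelled as in the target: C1 methyl-bearing fusion carbon, C2/C3 CH2, C4 carbinol carbon with isopropyl, C5 fusion CH, C6 acyloxy carbon, C7 carbinol, C8/C9 epoxide carbons (methyl on C8), C10 CH2. β is the face of the C1 methyl, α the face of H-5. Hydrindane intermediates 14–16 keep these labels; they have no C8, so C7 is bonded to C9.
- Assumption: 4-(tert-butyldimethylsilyloxy)benzoic acid (23) is treated as purchasable; otherwise it is one step from 4-hydroxybenzoic acid (TBSCl/imidazole, then K2CO3/MeOH).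
- The two silyl ethers of precursor 16 are removed together in step 12, so no protecting-group exchange is needed after the ring enlargement.

Step 1
Reactants: 1 3-ethoxycyclopent-2-en-1-one; 2 allylmagnesium bromide
Product: 4 3-allylcyclopent-2-en-1-one, via 1-allyl-3-ethoxycyclopent-2-en-1-ol 3 (not isolated)
Conditions: THF, 0 °C; then 1 M HCl, 0 °C, 15 min
Reagents that add atoms: water (O)
Why: Stork–Danheiser transposition, in which 1,2-addition of the Grignard reagent to the vinylogous ester is followed by acid-induced loss of the tertiary hydroxyl and hydrolysis of the ethoxy-stabilised cation to the 3-substituted enone; the acid contact is short and cold so that the allyl double bond does not move into conjugation.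

Step 2
Reactants: 5 (benzyloxy)acetaldehyde; 6 formaldehyde
Product: 7 2-(benzyloxy)prop-2-enal
Conditions: 37% aq. CH2O, pyrrolidine (10 mol%), EtCO2H (10 mol%), i-PrOH, 45 °C
Reagents that add atoms: none
Why: Amine-catalysed Mannich condensation–elimination (α-methylenation of an aldehyde) turns the α-CH2 into the 1,1-disubstituted enol-ether alkene, and the product is used freshly to avoid polymerisation.

Step 3
Reactants: 4 3-allylcyclopent-2-en-1-one; 8 trimethylaluminium; 7 2-(benzyloxy)prop-2-enal
Product: 10 (2S,3R)-3-allyl-2-[(1R)-2-(benzyloxy)-1-hydroxyprop-2-en-1-yl]-3-methylcyclopentan-1-one, via dimethylaluminium enolate 9 (not isolated)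
Conditions: Cu(OTf)2 (2.5 mol%), chiral sulfonate-NHC·Ag complex (3 mol%), THF, −78 → −50 °C; then 7, −78 → −40 °C; aq. Rochelle salt
Reagents that add atoms: none
Why: Copper-catalysed asymmetric conjugate addition of the methylaluminium reagent to the β-substituted cyclopentenone sets the quaternary C1 as R under ligand control, and the regiodefined aluminium enolate is trapped in a tandem aldol addition through a closed Zimmerman–Traxler chair (cyclic E-enolate, hence anti C5/C6) on the face opposite the larger allyl group, which places the new side chain cis to the C1 methyl.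

Step 4
Reactants: 10 (2S,3R)-3-allyl-2-[(1R)-2-(benzyloxy)-1-hydroxyprop-2-en-1-yl]-3-methylcyclopentan-1-one
Product: 11 (2S,3R)-3-allyl-2-[(1R)-2-(benzyloxy)-1-(tert-butyldimethylsilyloxy)prop-2-en-1-yl]-3-methylcyclopentan-1-one
Conditions: TBSOTf, 2,6-lutidine, CH2Cl2, −78 °C
Reagents that add atoms: tert-butyldimethylsilyl triflate (CC(C)(C)[Si](C)(C)OS(=O)(=O)C(F)(F)F)
Why: Silyl-triflate etherification of the secondary aldol hydroxyl is fast at low temperature under a non-nucleophilic base, leaves the enol ether intact and blocks retro-aldol cleavage and β-elimination in the organometallic step that follows.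

Step 5
Reactants: 11 (2S,3R)-3-allyl-2-[(1R)-2-(benzyloxy)-1-(tert-butyldimethylsilyloxy)prop-2-en-1-yl]-3-methylcyclopentan-1-one; 12 isopropylmagnesium chloride
Product: 13 (1R,2S,3R)-3-allyl-2-[(1R)-2-(benzyloxy)-1-(tert-butyldimethylsilyloxy)prop-2-en-1-yl]-3-methyl-1-(propan-2-yl)cyclopentan-1-ol
Conditions: anhydrous CeCl3, THF, −78 → 0 °C; aqueous quench
Reagents that add atoms: none
Why: Organocerium addition (Grignard reagent transmetalated with CeCl3) suppresses enolisation and β-hydride reduction of the hindered α-branched cyclopentanone, and the isopropyl group enters the C4 carbonyl on the face anti to the bulky C5 side chain, which gives 4α-isopropyl and 4β-hydroxyl (4R).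

Step 6
Reactants: 13 (1R,2S,3R)-3-allyl-2-[(1R)-2-(benzyloxy)-1-(tert-butyldimethylsilyloxy)prop-2-en-1-yl]-3-methyl-1-(propan-2-yl)cyclopentan-1-ol
Product: 15 6α-(tert-butyldimethylsilyloxy)-4β-hydroxy-4α-isopropyl-1β-methyl-trans-hydrindan-7-one, via cyclic benzyl enol ether 14 (not isolated)
Conditions: Grubbs II (5 mol%), toluene, 80 °C; then THF, 1 M HCl, rt
Reagents that add atoms: water (O)
Why: Ring-closing metathesis starts at the terminal allyl alkene and closes onto the 1,1-disubstituted enol ether to form the six-membered ring (C7=C9) with loss of ethene, the trans fusion being fixed beforehand by the trans-disposed substituents on C1 and C5; dilute acid then hydrolyses the trisubstituted enol ether to the C7 ketone without cleaving the secondary TBS ether, whose equatorial 6α orientation is also the thermodynamically preferred one.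

Step 7
Reactants: 15 6α-(tert-butyldimethylsilyloxy)-4β-hydroxy-4α-isopropyl-1β-methyl-trans-hydrindan-7-one
Product: 16 6α-(tert-butyldimethylsilyloxy)-4α-isopropyl-1β-methyl-4β-(trimethylsilyloxy)-trans-hydrindan-7-one
Conditions: 1-(trimethylsilyl)imidazole, CH2Cl2, 40 °C
Reagents that add atoms: 1-(trimethylsilyl)imidazole (C[Si](C)(C)n1ccnc1)
Why: Neutral silyl transfer from the N-silylimidazole caps the hindered tertiary alcohol without enolising the ketone, which removes the only protic group that could quench diazoethane at the Lewis acid.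

Step 8
Reactants: 17 N-ethyl-N-nitrosourea
Product: 18 diazoethane
Conditions: 40% aq. KOH, toluene, 0 °C; toluene layer dried over KOH pellets, titrated, used cold behind a shield
Reagents that add atoms: none
Why: Base-induced fragmentation of an N-alkyl-N-nitrosourea is the standard preparation of a non-stabilised diazoalkane, delivered here as a dry toluene solution suited to Lewis-acid catalysis.

Step 9
Reactants: 16 6α-(tert-butyldimethylsilyloxy)-4α-isopropyl-1β-methyl-4β-(trimethylsilyloxy)-trans-hydrindan-7-one; 18 diazoethane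
Product: 19 6α-(tert-butyldimethylsilyloxy)-4α-isopropyl-1β,8β-dimethyl-4β-(trimethylsilyloxy)-trans-perhydroazulen-7-one
Conditions: Sc(OTf)3 (10 mol%), 18 (2.5 equiv, toluene), toluene/CH2Cl2, −78 °C
Reagents that add atoms: none
Why: Scandium triflate binds the C7 ketone, the nucleophilic carbon of diazoethane attacks it to give a β-alkoxy diazonium species (new C7–C8 bond), and C9 then moves from C7 to C8 as dinitrogen leaves (new C8–C9 bond), which restores the carbonyl at C7. The closest known reaction type is the Lewis-acid-catalysed homologation of cyclic ketones with non-stabilised diazoalkanes, a Tiffeneau–Demjanov-type ring enlargement. The seven-membered ring (C1, C10, C9, C8, C7, C6, C5) is therefore not closed by a cyclisation; it arises by a 1,2-alkyl shift that inserts one carbon into the existing six-membered ring. The new C8 centre is fixed by the substrate (approach of the diazoalkane to the rigid trans-hydrindanone followed by stereospecific migration), and either epimer serves because C8 becomes trigonal in steps 10 and 11. The step needs C9 (CH2) to migrate in preference to C6 and the reaction to stop after one insertion: the inductively withdrawing, bulky silyloxy group on the more substituted C6 lowers its migratory aptitude, and the product ketone, now branched on both α-carbons, is much less reactive towards a second addition. The silyl ethers on O4 and O6 keep protic groups away from the diazoalkane, and the stereocentres C1, C4, C5 and C6 are not touched.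

Step 10
Reactants: 19 6α-(tert-butyldimethylsilyloxy)-4α-isopropyl-1β,8β-dimethyl-4β-(trimethylsilyloxy)-trans-perhydroazulen-7-one
Product: 20 6α-(tert-butyldimethylsilyloxy)-4α-isopropyl-1β,8-dimethyl-4β,7-bis(trimethylsilyloxy)-trans-hydroazul-7-ene
Conditions: LDA, TMSCl, THF, −78 °C
Reagents that add atoms: chlorotrimethylsilane (C[Si](C)(C)Cl)
Why: Kinetic enolisation with in situ silylation should take place at C8 because the C6–H is shielded and electronically deactivated by its α-silyloxy group, and the resulting tetrasubstituted C7=C8 silyl enol ether removes the uncontrolled C8 centre.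

Step 11
Reactants: 20 6α-(tert-butyldimethylsilyloxy)-4α-isopropyl-1β,8-dimethyl-4β,7-bis(trimethylsilyloxy)-trans-hydroazul-7-ene
Product: 21 6α-(tert-butyldimethylsilyloxy)-4α-isopropyl-1β,8-dimethyl-4β-(trimethylsilyloxy)-trans-hydroazul-8-en-7-one
Conditions: Pd(OAc)2 (1.1 equiv), MeCN, 40 °C
Reagents that add atoms: none
Why: Saegusa–Ito oxidation, in which the palladium(II) enolate formed from the silyl enol ether undergoes β-hydride elimination towards C9 and gives the endocyclic, conjugated 8-methyl-8-en-7-one as the more stable alkene isomer.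

Step 12
Reactants: 21 6α-(tert-butyldimethylsilyloxy)-4α-isopropyl-1β,8-dimethyl-4β-(trimethylsilyloxy)-trans-hydroazul-8-en-7-one
Product: 22 4β,6α-dihydroxy-4α-isopropyl-1β,8-dimethyl-trans-hydroazul-8-en-7-one
Conditions: 48% aq. HF, MeCN, 0 °C → rt
Reagents that add atoms: none
Why: Acidic fluoride desilylation removes the tertiary TMS and the secondary TBS ether in one operation under non-basic conditions, so the α-hydroxy enone is released without α-ketol rearrangement and the equatorial 6α-hydroxyl is retained.

Step 13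
Reactants: 22 4β,6α-dihydroxy-4α-isopropyl-1β,8-dimethyl-trans-hydroazul-8-en-7-one; 23 4-(tert-butyldimethylsilyloxy)benzoic acid
Product: 24 4β-hydroxy-4α-isopropyl-1β,8-dimethyl-7-oxo-trans-hydroazul-8-en-6α-yl 4-(tert-butyldimethylsilyloxy)benzoate
Conditions: DCC, DMAP (cat.), CH2Cl2, rt
Reagents that add atoms: none
Why: Steglich esterification acylates the secondary 6-hydroxyl selectively, since the tertiary 4-hydroxyl next to the isopropyl group is too hindered to react, and the silyl-protected acid prevents self-condensation through the phenol.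

Step 14
Reactants: 24 4β-hydroxy-4α-isopropyl-1β,8-dimethyl-7-oxo-trans-hydroazul-8-en-6α-yl 4-(tert-butyldimethylsilyloxy)benzoate
Product: 25 4β,7β-dihydroxy-4α-isopropyl-1β,8-dimethyl-trans-hydroazul-8-en-6α-yl 4-(tert-butyldimethylsilyloxy)benzoate
Conditions: NaBH4, CeCl3·7H2O, MeOH, −78 °C
Reagents that add atoms: none
Why: Luche reduction gives clean 1,2-reduction of the enone, and the small hydride should attack C7 from the α-face in an axial-type trajectory anti to the pseudo-axial C6–H, which places the new hydroxyl pseudo-equatorial and β (7R), trans to the 6α-ester, while the low temperature and near-neutral medium guard against O6→O7 acyl migration.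

Step 15
Reactants: 25 4β,7β-dihydroxy-4α-isopropyl-1β,8-dimethyl-trans-hydroazul-8-en-6α-yl 4-(tert-butyldimethylsilyloxy)benzoate
Product: 26 4β-hydroxy-4α-isopropyl-1β,8-dimethyl-7β-(triethylsilyloxy)-trans-hydroazul-8-en-6α-yl 4-(tert-butyldimethylsilyloxy)benzoate
Conditions: TESCl, imidazole, DMF, 0 °C → rt
Reagents that add atoms: chlorotriethylsilane (CC[Si](Cl)(CC)CC)
Why: Silyl-chloride etherification of the secondary allylic alcohol (the tertiary 4-OH does not react) switches off hydroxyl-directed syn epoxidation and adds bulk to the β-face of the C8=C9 alkene.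

Step 16
Reactants: 26 4β-hydroxy-4α-isopropyl-1β,8-dimethyl-7β-(triethylsilyloxy)-trans-hydroazul-8-en-6α-yl 4-(tert-butyldimethylsilyloxy)benzoate
Product: 27 8α,9α-epoxy-4β-hydroxy-4α-isopropyl-1β,8β-dimethyl-7β-(triethylsilyloxy)-trans-perhydroazulen-6α-yl 4-(tert-butyldimethylsilyloxy)benzoate
Conditions: mCPBA, NaHCO3, CH2Cl2, 0 °C
Reagents that add atoms: mCPBA (OOC(=O)c1cccc(Cl)c1)
Why: Prilezhaev epoxidation of the electron-rich trisubstituted alkene should occur on the α-face, anti to the 7β-silyloxy group and to the β-oriented C1 methyl, which sets C8 (S) and C9 (S) in one step under buffered conditions that leave the ester and the silyl ethers alone.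

Step 17
Reactants: 27 8α,9α-epoxy-4β-hydroxy-4α-isopropyl-1β,8β-dimethyl-7β-(triethylsilyloxy)-trans-perhydroazulen-6α-yl 4-(tert-butyldimethylsilyloxy)benzoate
Product: 28 (1R,4R,5S,6R,7S,8R,9S)-8,9-epoxy-4,7-dihydroxy-4-isopropyl-1,8-dimethyl-trans-perhydroazulen-6-yl 4-hydroxybenzoate
Conditions: TBAF, AcOH (1:1), THF, 0 °C → rt
Reagents that add atoms: none
Why: Buffered fluoride desilylation cleaves the aryl TBS and the secondary TES ether, while the acetic acid buffer prevents alkoxide-driven acyl migration, Payne rearrangement of the trans-epoxy alcohol and epoxide opening.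

Compound list
1 | 3-ethoxycyclopent-2-en-1-one | CCOC1=CC(=O)CC1 | starting material
2 | allylmagnesium bromide | C=CC[Mg]Br | starting material
3 | 1-allyl-3-ethoxycyclopent-2-en-1-ol (racemic, formed as its magnesium alkoxide) | CCOC1=CC(O)(CC=C)CC1 | intermediate
4 | 3-allylcyclopent-2-en-1-one | C=CCC1=CC(=O)CC1 | intermediate
5 | (benzyloxy)acetaldehyde | O=CCOCc1ccccc1 | starting material
6 | formaldehyde (37% aqueous) | C=O | starting material
7 | 2-(benzyloxy)prop-2-enal | C=C(OCc1ccccc1)C=O | intermediate
8 | trimethylaluminium | C[Al](C)C | starting material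
9 | dimethylaluminium (R)-3-allyl-3-methylcyclopent-1-en-1-olate | C=CC[C@@]1(C)CCC(O[Al](C)C)=C1 | intermediate
10 | (2S,3R)-3-allyl-2-[(1R)-2-(benzyloxy)-1-hydroxyprop-2-en-1-yl]-3-methylcyclopentan-1-one | C=CC[C@@]1(C)CCC(=O)[C@@H]1[C@@H](O)C(=C)OCc1ccccc1 | intermediate
11 | (2S,3R)-3-allyl-2-[(1R)-2-(benzyloxy)-1-(tert-butyldimethylsilyloxy)prop-2-en-1-yl]-3-methylcyclopentan-1-one | C=CC[C@@]1(C)CCC(=O)[C@@H]1[C@@H](O[Si](C)(C)C(C)(C)C)C(=C)OCc1ccccc1 | intermediate
12 | isopropylmagnesium chloride | CC(C)[Mg]Cl | starting material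
13 | (1R,2S,3R)-3-allyl-2-[(1R)-2-(benzyloxy)-1-(tert-butyldimethylsilyloxy)prop-2-en-1-yl]-3-methyl-1-(propan-2-yl)cyclopentan-1-ol | C=CC[C@@]1(C)CC[C@@](O)(C(C)C)[C@@H]1[C@@H](O[Si](C)(C)C(C)(C)C)C(=C)OCc1ccccc1 | intermediate
14 | 7-benzyloxy-6α-(tert-butyldimethylsilyloxy)-4α-isopropyl-1β-methyl-trans-hydrind-7(9)-en-4β-ol | CC(C)[C@]1(O)CC[C@]2(C)CC=C(OCc3ccccc3)[C@H](O[Si](C)(C)C(C)(C)C)[C@H]21 | intermediate
15 | 6α-(tert-butyldimethylsilyloxy)-4β-hydroxy-4α-isopropyl-1β-methyl-trans-hydrindan-7-one (5α-H) | CC(C)[C@]1(O)CC[C@]2(C)CCC(=O)[C@H](O[Si](C)(C)C(C)(C)C)[C@H]21 | intermediate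
16 | 6α-(tert-butyldimethylsilyloxy)-4α-isopropyl-1β-methyl-4β-(trimethylsilyloxy)-trans-hydrindan-7-one; systematic: (3R,3aS,4R,7aR)-4-[(tert-butyldimethylsilyl)oxy]-7a-methyl-3-(propan-2-yl)-3-[(trimethylsilyl)oxy]octahydro-5H-inden-5-one | CC(C)[C@]1(O[Si](C)(C)C)CC[C@]2(C)CCC(=O)[C@H](O[Si](C)(C)C(C)(C)C)[C@H]21 | intermediate
17 | N-ethyl-N-nitrosourea | CCN(N=O)C(N)=O | starting material
18 | diazoethane | CC=[N+]=[N-] | intermediate
19 | 6α-(tert-butyldimethylsilyloxy)-4α-isopropyl-1β,8β-dimethyl-4β-(trimethylsilyloxy)-trans-perhydroazulen-7-one (8β-methyl drawn; the 8α-epimer is equally usable) | CC(C)[C@]1(O[Si](C)(C)C)CC[C@]2(C)CC[C@@H](C)C(=O)[C@H](O[Si](C)(C)C(C)(C)C)[C@H]21 | intermediate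
20 | 6α-(tert-butyldimethylsilyloxy)-4α-isopropyl-1β,8-dimethyl-4β,7-bis(trimethylsilyloxy)-trans-hydroazul-7-ene | CC(C)[C@]1(O[Si](C)(C)C)CC[C@]2(C)CCC(C)=C(O[Si](C)(C)C)[C@H](O[Si](C)(C)C(C)(C)C)[C@H]21 | intermediate
21 | 6α-(tert-butyldimethylsilyloxy)-4α-isopropyl-1β,8-dimethyl-4β-(trimethylsilyloxy)-trans-hydroazul-8-en-7-one | CC(C)[C@]1(O[Si](C)(C)C)CC[C@]2(C)CC=C(C)C(=O)[C@H](O[Si](C)(C)C(C)(C)C)[C@H]21 | intermediate
22 | 4β,6α-dihydroxy-4α-isopropyl-1β,8-dimethyl-trans-hydroazul-8-en-7-one | CC(C)[C@]1(O)CC[C@]2(C)CC=C(C)C(=O)[C@H](O)[C@H]21 | intermediate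
23 | 4-(tert-butyldimethylsilyloxy)benzoic acid | O=C(O)c1ccc(O[Si](C)(C)C(C)(C)C)cc1 | starting material
24 | 4β-hydroxy-4α-isopropyl-1β,8-dimethyl-7-oxo-trans-hydroazul-8-en-6α-yl 4-(tert-butyldimethylsilyloxy)benzoate | CC(C)[C@]1(O)CC[C@]2(C)CC=C(C)C(=O)[C@H](OC(=O)c3ccc(O[Si](C)(C)C(C)(C)C)cc3)[C@H]21 | intermediate
25 | 4β,7β-dihydroxy-4α-isopropyl-1β,8-dimethyl-trans-hydroazul-8-en-6α-yl 4-(tert-butyldimethylsilyloxy)benzoate | CC(C)[C@]1(O)CC[C@]2(C)CC=C(C)[C@@H](O)[C@H](OC(=O)c3ccc(O[Si](C)(C)C(C)(C)C)cc3)[C@H]21 | intermediate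
26 | 4β-hydroxy-4α-isopropyl-1β,8-dimethyl-7β-(triethylsilyloxy)-trans-hydroazul-8-en-6α-yl 4-(tert-butyldimethylsilyloxy)benzoate | CC(C)[C@]1(O)CC[C@]2(C)CC=C(C)[C@@H](O[Si](CC)(CC)CC)[C@H](OC(=O)c3ccc(O[Si](C)(C)C(C)(C)C)cc3)[C@H]21 | intermediate
27 | 8α,9α-epoxy-4β-hydroxy-4α-isopropyl-1β,8β-dimethyl-7β-(triethylsilyloxy)-trans-perhydroazulen-6α-yl 4-(tert-butyldimethylsilyloxy)benzoate | CC(C)[C@]1(O)CC[C@]2(C)C[C@@H]3O[C@]3(C)[C@@H](O[Si](CC)(CC)CC)[C@H](OC(=O)c3ccc(O[Si](C)(C)C(C)(C)C)cc3)[C@H]21 | intermediate
28 | (1R,4R,5S,6R,7S,8R,9S)-8,9-epoxy-4,7-dihydroxy-4-isopropyl-1,8-dimethyl-trans-perhydroazulen-6-yl 4-hydroxybenzoate (1β-Me, 5α-H, 4β-OH, 6α-aroyloxy, 7β-OH, 8α,9α-epoxide) | CC(C)[C@]1(O)CC[C@]2(C)C[C@@H]3O[C@]3(C)[C@@H](O)[C@H](OC(=O)c3ccc(O)cc3)[C@H]21 | target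

Total step count: 17. Longest linear sequence: 15 steps (1, 3–7, 9–17); steps 2 and 8 are one-step side branches that prepare aldehyde 7 and diazoethane 18.

Steps most likely to fail

Step 9 (ring enlargement). The risks are a competing shift of C6 that would give the regioisomeric ketone, slow addition of the secondary diazoalkane to the flanked carbonyl with decomposition of the reagent, a second insertion, and loss of the tertiary TMS ether at the Lewis acid. The fallback fixes the migrating bond in advance through an enol ether. Setting out from 16, kinetic deprotonation at the C9 methylene (LDA, TMSCl, THF, −78 °C) should give the C7=C9 trimethylsilyl enol ether F1. Dibromocarbene addition (CHBr3, KOt-Bu, pentane, −20 °C) should give the 8,8-dibromo-7-(trimethylsilyloxy) cyclopropane F2. Heating in toluene with pyridine should open the cyclopropane, with loss of the silyl group and one bromide, to the ring-enlarged 8-bromo-8-en-7-one F3. Suzuki–Miyaura coupling with methylboronic acid (Pd(dppf)Cl2, K3PO4, dioxane/H2O, 80 °C) then puts the methyl on C8 and comes back to the route at enone 21, so that steps 10 and 11 are not needed.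

Step 3 (conjugate addition/aldol). The risks are methyl transfer from residual trimethylaluminium to the aldehyde, sluggish aldolisation of the aluminium enolate, and weak discrimination between the methyl and allyl faces at C5 or between anti and syn addition. The fallback separates the two bond formations. Setting out from 4, the same conjugate addition is run and enolate 9 is silylated (TESOTf, −78 °C) to give (R)-3-allyl-3-methyl-1-(triethylsilyloxy)cyclopent-1-ene F4, which is isolated. MeLi (THF, 0 °C) regenerates an aluminium-free lithium enolate; transmetalation with ZnCl2 and addition of 7 at −78 °C should then give the anti aldol through a tight zinc chair transition state. The fallback comes back to the route at 10.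

Step 14 (enone reduction). The risks are hydride delivery to the β-face, which would give the 7α-alcohol, and acyl migration from O6 to O7 in the intermediate borate. The fallback reduces before acylation and delivers the hydride from the neighbouring hydroxyl. Setting out from 22, Me4NBH(OAc)3 (MeCN/AcOH, −30 °C) exchanges a ligand with the 6α-hydroxyl and should transfer hydride internally to the α-face of C7, giving 4α-isopropyl-1β,8-dimethyl-trans-hydroazul-8-ene-4β,6α,7β-triol F5. The more accessible allylic 7-hydroxyl is then silylated (TESCl, imidazole, DMF, −20 °C) to the 7β-triethylsilyl ether F6. Steglich esterification of the remaining 6-hydroxyl with 23 (DCC, DMAP, CH2Cl2) comes back to the route at 26.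

Further compounds
F1 | step 9 | 6α-(tert-butyldimethylsilyloxy)-4α-isopropyl-1β-methyl-4β,7-bis(trimethylsilyloxy)-trans-hydrind-7(9)-ene | CC(C)[C@]1(O[Si](C)(C)C)CC[C@]2(C)CC=C(O[Si](C)(C)C)[C@H](O[Si](C)(C)C(C)(C)C)[C@H]21
F2 | step 9 | 8,8-dibromo-7,9-cyclo adduct of F1 (7-trimethylsilyloxy dibromocyclopropane; cyclopropane face not controlled, both faces converge) | CC(C)[C@]1(O[Si](C)(C)C)CC[C@]2(C)CC3C(Br)(Br)C3(O[Si](C)(C)C)[C@H](O[Si](C)(C)C(C)(C)C)[C@H]21
F3 | step 9 | 8-bromo-6α-(tert-butyldimethylsilyloxy)-4α-isopropyl-1β-methyl-4β-(trimethylsilyloxy)-trans-hydroazul-8-en-7-one | CC(C)[C@]1(O[Si](C)(C)C)CC[C@]2(C)CC=C(Br)C(=O)[C@H](O[Si](C)(C)C(C)(C)C)[C@H]21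
F4 | step 3 | (R)-3-allyl-3-methyl-1-(triethylsilyloxy)cyclopent-1-ene | C=CC[C@@]1(C)CCC(O[Si](CC)(CC)CC)=C1
F5 | step 14 | 4α-isopropyl-1β,8-dimethyl-trans-hydroazul-8-ene-4β,6α,7β-triol | CC(C)[C@]1(O)CC[C@]2(C)CC=C(C)[C@@H](O)[C@H](O)[C@H]21
F6 | step 14 | 4α-isopropyl-1β,8-dimethyl-7β-(triethylsilyloxy)-trans-hydroazul-8-ene-4β,6α-diol | CC(C)[C@]1(O)CC[C@]2(C)CC=C(C)[C@@H](O[Si](CC)(CC)CC)[C@H](O)[C@H]21
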